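- The rate constants of this flask are not given, but one constant of the books is: X takes one Z to become J and J takes a second to become D, so D holds two Z and L holds 3.

| flask | Q | Z | remark | time |
|---|---|---|---|---|
| winter | 0.028 M | 2 equiv | run made earlier |  |
| dawn | 0.044 M | 2 equiv | run made earlier |  |
| flask | 0.020 M | 2.00 equiv |  | 40 min |

| run | time / min | D / % | L / % | Q / % |
|---|---|---|---|---|
| winter | 2.50 | 88.6 | 2.3 | 0 |
| winter | 4.00 | 94.3 | 0.1 | 0.5 |
| winter | 6.00 | 96.5 | 0 | 0.1 |
| winter | 10.0 | 98.3 | 0.7 | 0 |
| winter | 15.0 | 99.0 | 0 | 0 |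
| winter | 20.0 | 99.6 | 0.1 | 0 |
| winter | 30.0 | 99.5 | 0.1 | 0 |
| dawn | 1.50 | 16.6 | 24.4 | 56.8 |
| dawn | 5.00 | 92.8 | 0 | 0.7 |
| dawn | 10.0 | 96.8 | 0 | 0 |
| dawn | 15.0 | 97.4 | 0.2 | 0.5 |
| dawn | 20.0 | 98.3 | 0.2 | 0.7 |
| dawn | 25.0 | 99.4 | 0.4 | 1.0 |
| dawn | 30.0 | 99.6 | 0.1 | 0.1 |

(standard deviation of a reading: 0.5 percentage points)

- equivalents of Z to Q, everything else as given, that leave most D at 40 min
- the amount of D then, in percent of the Q charged
- the amount of D with the amounts as given

- solid, in amounts per volume of the solution: Q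
- steps thought possible: X + Z -> J; Z + J -> D; Z + D <-> L; L <-> E; Q <-> X
- at the start none of Q is in solution

- The ledger ceiling, the Z charged over the 2 equiv per Q used in winter, which is what D takes, is the share of Q that the charge can carry to D; for this flask it is 100%.
- The first entry is a loan: in dawn at 1.50 min, L holds 36.6% of the Z charged and D holds 16.6%, with 56.8% of Q still solid. By 5.00 min, dawn reads L 0% and D 92.8%, so the Z lent to L is no longer read there.
- The closing entry comes from winter: at 30.0 min, D and L together hold 99.6% of the Z charged, and the remainder lies within the scatter of 0.5 percentage points.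
- The reckoning here takes the ceiling less the gap still open in winter at that time, which gives 99.6% of D for this flask. A charge under 2 equiv lowers the ceiling, while a surplus has D to turn into L, so the charge chosen is 2 equiv.
- The forecast gives 2 equiv (1.98 equiv to 2.03 equiv), 99.7% of D at that charge (99.2% to 100%), and 99.6% for the flask (98.8% to 100%), holding that “L and E are reversible and feed back to D, with no lasting loss”.

    X + Z → J (k = 61.2 L mol⁻¹ s⁻¹)
    Z + J → D (k = 67.9 L mol⁻¹ s⁻¹)
    Z + D ⇌ L (K = 41.0 L mol⁻¹, k = 32.2 L mol⁻¹ s⁻¹)
    L ⇌ E (K = 0.690, k = 0.00201 s⁻¹)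
    Q ⇌ X, rate k5*(cs5 - [X]) while solid is left; crystals form when [X] > cs5 (solubility = 16.0 mM, k = 0.0133 s⁻¹)

- The flask gives 99.8% of D at 40 min, and the best charge is 2.00 equiv, with 99.8% of D. That D stands 0.2 points under the ceiling of 100%, with J at 0.0953%. A neighbour flask, charged with 1.20 equiv of Z, has a ceiling of 60.0%. Z, the limiting reagent there, stands at 0% of its charge, and J holds 7.47% with one Z each, so the books leave 56.3% for D, and that neighbour holds 56.3% of D.

The earlier runs and the new flask stem from a simulated flask with constants of no real substance, noise included.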